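**Retrosynthetic overview**

- Feature: ring C is a 4-pyranone (O1–C2–C3–C4–C4a–C8a) whose C4 carbonyl is bonded to C4a, the ring A carbon lying between C8a (which bears O1) and the oxygenated C5. An aryl anion at C4a can therefore close ring C by attacking an ester carbon that becomes C4.
- Last disconnection: the C5 and C7 phenols are unmasked from triisopropylsilyl ethers by fluoride, which leaves the 4'-O-prenyl ether intact.
- Key disconnection C4–C4a: bromine–lithium exchange on an (E)-β-aryloxy-α-methoxycinnamate, then intramolecular acylation. Ring C is the only ring formed; rings A and B come from phloroglucinol and methyl 4-hydroxybenzoate.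
- O1–C2 disconnection: addition–elimination of a 2-bromophenoxide on the (E)-β-chloro-α-methoxycinnamate, itself made from the β-keto ester (crossed Claisen of methyl 4-prenyloxybenzoate with methyl methoxyacetate).
- The bromophenol comes from phloroglucinol by bis-silylation and bromination ortho to the free hydroxyl.

Key step: step 7

Remark: flavone numbering is used for ring atoms; for open-chain compounds the propenoate numbering is stated explicitly; anhydrous phloroglucinol is assumed.

Step 1
Reactants: 1 methyl 4-hydroxybenzoate; 2 prenyl bromide (1-bromo-3-methylbut-2-ene)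
Product: 3 methyl 4-(3-methylbut-2-enyloxy)benzoate
Conditions: 2 (1.2 equiv), K2CO3, acetone, reflux
Reagents that add atoms: none
Why: Williamson ether synthesis, in which the phenoxide of 1 (acidified by the para ester) displaces bromide from the primary allylic carbon (SN2) and should give the O-prenyl ether.

Step 2
Reactants: 3 methyl 4-(3-methylbut-2-enyloxy)benzoate; 4 methyl methoxyacetate
Product: 6 methyl 2-methoxy-3-[4-(3-methylbut-2-enyloxy)phenyl]-3-oxopropanoate, via lithium enolate of methyl methoxyacetate 5 (not isolated)
Conditions: 4 (2.2 equiv), LiN(i-Pr)2 (2.2 equiv), THF, –78 °C; then 3, –78 → 0 °C; aq. NH4Cl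
Reagents that add atoms: none
Why: Crossed Claisen condensation, in which 3 has no α-hydrogen and can only be the acceptor, the preformed enolate 5 is the only carbon nucleophile, and the second equivalent of enolate deprotonates the β-keto ester as it forms and drives the acylation forward (6 is racemic at C2, a centre removed in step 3).

Step 3
Reactants: 6 methyl 2-methoxy-3-[4-(3-methylbut-2-enyloxy)phenyl]-3-oxopropanoate
Product: 7 methyl (E)-3-chloro-2-methoxy-3-[4-(3-methylbut-2-enyloxy)phenyl]prop-2-enoate
Conditions: Ph3P (2 equiv), CCl4 (5 equiv), MeCN, 60 °C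
Reagents that add atoms: carbon tetrachloride, ClC(Cl)(Cl)Cl
Why: Appel-type deoxychlorination of a β-keto ester enol, in which the hydrogen-bonded enol is phosphonylated on the ketone oxygen and chloride replaces Ph3PO at propenoate C3 by addition–elimination under neutral conditions that should spare the acid-sensitive prenyl ether; chlorine cis to the ester (aryl trans to the ester, as in the stable isomers of β-chloro- and α-alkoxycinnamates) is expected to prevail, the (E) isomer is purified by chromatography, and its geometry is to be confirmed by NOE between the methoxy group on propenoate C2 and the ortho hydrogens of the aryl ring.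

Step 4
Reactants: 8 phloroglucinol
Product: 9 3,5-bis(triisopropylsilyloxy)phenol
Conditions: TIPSCl (2.05 equiv), imidazole (4 equiv), DMF, 0 °C → rt
Reagents that add atoms: triisopropylsilyl chloride (TIPSCl), CC(C)[Si](Cl)(C(C)C)C(C)C
Why: O-silylation of phenols with a silyl chloride and imidazole, in which the three hydroxyls are equivalent so no regiochemical question arises, and two equivalents of the bulky chloride should favour the bis-ether, which is separated from the recyclable mono- and tris-silyl ethers.

Step 5
Reactants: 9 3,5-bis(triisopropylsilyloxy)phenol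
Product: 10 2-bromo-3,5-bis(triisopropylsilyloxy)phenol
Conditions: NBS (1.0 equiv), i-Pr2NH (10 mol %), CH2Cl2, –78 → –20 °C
Reagents that add atoms: N-bromosuccinimide (NBS), O=C1CCC(=O)N1Br
Why: Amine-catalysed ortho-bromination of a phenol (electrophilic aromatic substitution), in which the two positions ortho to the free hydroxyl are equivalent, the remaining position is shielded between two bulky silyloxy groups, and one equivalent of NBS at low temperature should stop at the monobromide.

Step 6
Reactants: 7 methyl (E)-3-chloro-2-methoxy-3-[4-(3-methylbut-2-enyloxy)phenyl]prop-2-enoate; 10 2-bromo-3,5-bis(triisopropylsilyloxy)phenol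
Product: 11 methyl (E)-3-[2-bromo-3,5-bis(triisopropylsilyloxy)phenoxy]-2-methoxy-3-[4-(3-methylbut-2-enyloxy)phenyl]prop-2-enoate
Conditions: 10 (1.05 equiv), Cs2CO3 (1.5 equiv), dry DMF, 50 °C
Reagents that add atoms: none
Why: Nucleophilic vinylic substitution (addition–elimination, SNV) of a β-chloroacrylate by a phenoxide, in which the caesium phenoxide of 10 adds to propenoate C3 and chloride leaves from the short-lived ester enolate after the least-motion rotation, so the substitution should proceed with retention and place the aryloxy group cis to the ester; the geometry of 11 is to be confirmed by NOE before the key step.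

Step 7
Reactants: 11 methyl (E)-3-[2-bromo-3,5-bis(triisopropylsilyloxy)phenoxy]-2-methoxy-3-[4-(3-methylbut-2-enyloxy)phenyl]prop-2-enoate
Product: 14 3-methoxy-2-[4-(3-methylbut-2-enyloxy)phenyl]-5,7-bis(triisopropylsilyloxy)-4H-chromen-4-one, via C4a aryllithium 12 (not isolated), via tetrahedral lithium alkoxide 13 (not isolated)
Conditions: t-BuLi (2.05 equiv), THF, –100 °C, then –78 → –40 °C; aq. NH4Cl
Reagents that add atoms: none
Why: t-BuLi should exchange the bromine of 11 within minutes at –100 °C, faster than it adds to the hindered, donor-substituted acrylate ester, and the second equivalent destroys the t-BuBr formed. The aryllithium 12, held between O1 and the C5 silyl ether, attacks the ester carbonyl that the (E) alkene places cis to the aryloxy oxygen; this closure of ring C is 6-exo-trig and forms C4–C4a. The tetrahedral alkoxide 13 then loses LiOMe to give the 4-pyranone, a vinylogous ester that should not accept a second nucleophile at this temperature. The closest known reaction type is the Parham cyclization, that is halogen–lithium exchange followed by intramolecular acylation of the aryllithium by an ester. No stereocentre remains in 14, since the C4 centre of 13 is lost on collapse. The step needs metalation at C4a only and no O-to-C silyl shift: the bromine fixes the site, the alkene geometry secures the reach, and the bulk of the triisopropylsilyl group together with the fast six-membered closure should keep 1,3-silyl migration from O5 to C4a from competing.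

Step 8
Reactants: 14 3-methoxy-2-[4-(3-methylbut-2-enyloxy)phenyl]-5,7-bis(triisopropylsilyloxy)-4H-chromen-4-one
Product: 15 5,7-dihydroxy-3-methoxy-2-[4-(3-methylbut-2-enyloxy)phenyl]-4H-chromen-4-one (5,7-dihydroxy-3-methoxy-4'-prenyloxyflavone)
Conditions: n-Bu4NF (2.4 equiv), AcOH (2.4 equiv), THF, 0 °C → rt
Reagents that add atoms: none
Why: Fluoride-induced cleavage of aryl silyl ethers, driven by Si–F bond formation, with acetic acid buffering the phenoxides so that the flavone and the prenyl ether should remain untouched.

**Compound list**

1 | methyl 4-hydroxybenzoate | COC(=O)c1ccc(O)cc1 | starting material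
2 | prenyl bromide (1-bromo-3-methylbut-2-ene) | CC(C)=CCBr | starting material
3 | methyl 4-(3-methylbut-2-enyloxy)benzoate | COC(=O)c1ccc(OCC=C(C)C)cc1 | intermediate
4 | methyl methoxyacetate | COCC(=O)OC | starting material
5 | lithium (E)-1,2-dimethoxyethen-1-olate (chelated lithium enolate of 4) | CO/C=C(\O[Li])OC | intermediate (not isolated)
6 | methyl 2-methoxy-3-[4-(3-methylbut-2-enyloxy)phenyl]-3-oxopropanoate (racemic) | COC(=O)C(OC)C(=O)c1ccc(OCC=C(C)C)cc1 | intermediate
7 | methyl (E)-3-chloro-2-methoxy-3-[4-(3-methylbut-2-enyloxy)phenyl]prop-2-enoate | COC(=O)/C(OC)=C(/c1ccc(OCC=C(C)C)cc1)Cl | intermediate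
8 | phloroglucinol | Oc1cc(O)cc(O)c1 | starting material
9 | 3,5-bis(triisopropylsilyloxy)phenol | Oc1cc(O[Si](C(C)C)(C(C)C)C(C)C)cc(O[Si](C(C)C)(C(C)C)C(C)C)c1 | intermediate
10 | 2-bromo-3,5-bis(triisopropylsilyloxy)phenol | Oc1cc(O[Si](C(C)C)(C(C)C)C(C)C)cc(O[Si](C(C)C)(C(C)C)C(C)C)c1Br | intermediate
11 | methyl (E)-3-[2-bromo-3,5-bis(triisopropylsilyloxy)phenoxy]-2-methoxy-3-[4-(3-methylbut-2-enyloxy)phenyl]prop-2-enoate | COC(=O)/C(OC)=C(/c1ccc(OCC=C(C)C)cc1)Oc1cc(O[Si](C(C)C)(C(C)C)C(C)C)cc(O[Si](C(C)C)(C(C)C)C(C)C)c1Br | intermediate
12 | methyl (E)-3-[2-lithio-3,5-bis(triisopropylsilyloxy)phenoxy]-2-methoxy-3-[4-(3-methylbut-2-enyloxy)phenyl]prop-2-enoate | COC(=O)/C(OC)=C(/c1ccc(OCC=C(C)C)cc1)Oc1cc(O[Si](C(C)C)(C(C)C)C(C)C)cc(O[Si](C(C)C)(C(C)C)C(C)C)c1[Li] | intermediate (not isolated)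
13 | lithium 3,4-dimethoxy-2-[4-(3-methylbut-2-enyloxy)phenyl]-5,7-bis(triisopropylsilyloxy)-4H-chromen-4-olate (racemic, transient) | COC1=C(c2ccc(OCC=C(C)C)cc2)Oc2cc(O[Si](C(C)C)(C(C)C)C(C)C)cc(O[Si](C(C)C)(C(C)C)C(C)C)c2C1(OC)O[Li] | intermediate (not isolated)
14 | 3-methoxy-2-[4-(3-methylbut-2-enyloxy)phenyl]-5,7-bis(triisopropylsilyloxy)-4H-chromen-4-one | COc1c(-c2ccc(OCC=C(C)C)cc2)oc2cc(O[Si](C(C)C)(C(C)C)C(C)C)cc(O[Si](C(C)C)(C(C)C)C(C)C)c2c1=O | intermediate
15 | 5,7-dihydroxy-3-methoxy-2-[4-(3-methylbut-2-enyloxy)phenyl]-4H-chromen-4-one | COc1c(-c2ccc(OCC=C(C)C)cc2)oc2cc(O)cc(O)c2c1=O | target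

Total step count: 8
Longest linear sequence: 6 steps (steps 1, 2, 3, 6, 7, 8)

**Steps most likely to fail**

Step 7 (key step). What may go wrong: addition of t-BuLi to the ester carbonyl or the acrylate double bond before exchange is complete; deprotonation next to the prenyl ether oxygen followed by Wittig rearrangement; or anionic 1,3-migration of the silyl group from O5 to the lithiated C4a in competition with ring closure. Fallback: the same C4–C4a closure with magnesium in place of lithium and iodine in place of bromine. It sets out from 9. Iodination with N-iodosuccinimide under the conditions of step 5 should give 2-iodo-3,5-bis(triisopropylsilyloxy)phenol F1. Its caesium phenoxide is coupled with 7 as in step 6 to give methyl (E)-3-[2-iodo-3,5-bis(triisopropylsilyloxy)phenoxy]-2-methoxy-3-[4-(3-methylbut-2-enyloxy)phenyl]prop-2-enoate F2. Iodine–magnesium exchange with i-PrMgCl·LiCl in THF at –40 °C, which tolerates methyl esters and should not trigger silyl migration, should give the arylmagnesium chloride F3. On warming to 0 °C F3 is expected to acylate itself at the ester (6-exo-trig, loss of methoxide) and return to the route at 14.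

Step 6. What may go wrong: erosion of the alkene geometry, either because the enolate formed on addition lives long enough to rotate or because phenoxide adds reversibly to the product; slow addition at the fully substituted propenoate C3 would aggravate this. The (Z) isomer cannot cyclise in step 7. Fallback: stereoconvergence by isomerisation in place of reliance on stereoretentive substitution. It sets out from the E/Z mixture obtained from 7 and 10. The isomers are separated by chromatography, and the (Z) isomer of 11 F4 is returned to an E/Z mixture by triplet-sensitised irradiation (catalytic thioxanthen-9-one, MeCN, 385 nm). The mixture is separated again, and the (E) material comes back to the route at 11.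

Step 3. What may go wrong: formation of both geometric isomers of the vinyl chloride because chloride delivery to the enoxyphosphonium salt is not stereospecific, or stalling at the hindered, donor-substituted propenoate C3. Fallback: a geometry-defined enol triflate and a palladium-catalysed C–O coupling in place of the chloride and the SNV reaction. It sets out from 6. Triflation of the lithium-chelated enolate (LiOTf, Et3N, Tf2O, CH2Cl2, –78 °C) should give methyl (E)-2-methoxy-3-[4-(3-methylbut-2-enyloxy)phenyl]-3-(trifluoromethylsulfonyloxy)prop-2-enoate F5, with the triflate cis to the ester as fixed by the chelate. F5 is then coupled with 10 (Pd2(dba)3 as source of zerovalent palladium, 2-(di-tert-butylphosphino)biphenyl, K3PO4, toluene, 80 °C), a known aryl enol ether synthesis from vinyl triflates and phenols that retains alkene geometry. This comes back to the route at 11. Oxidative addition to the electron-poor vinyl triflate should be much faster than to the hindered, electron-rich aryl bromide.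

**Further compounds**

F1 | step 7 | 2-iodo-3,5-bis(triisopropylsilyloxy)phenol | Oc1cc(O[Si](C(C)C)(C(C)C)C(C)C)cc(O[Si](C(C)C)(C(C)C)C(C)C)c1I
F2 | step 7 | methyl (E)-3-[2-iodo-3,5-bis(triisopropylsilyloxy)phenoxy]-2-methoxy-3-[4-(3-methylbut-2-enyloxy)phenyl]prop-2-enoate | COC(=O)/C(OC)=C(/c1ccc(OCC=C(C)C)cc1)Oc1cc(O[Si](C(C)C)(C(C)C)C(C)C)cc(O[Si](C(C)C)(C(C)C)C(C)C)c1I
F3 | step 7 | methyl (E)-3-[2-(chloromagnesio)-3,5-bis(triisopropylsilyloxy)phenoxy]-2-methoxy-3-[4-(3-methylbut-2-enyloxy)phenyl]prop-2-enoate | COC(=O)/C(OC)=C(/c1ccc(OCC=C(C)C)cc1)Oc1cc(O[Si](C(C)C)(C(C)C)C(C)C)cc(O[Si](C(C)C)(C(C)C)C(C)C)c1[Mg]Cl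
F4 | step 6 | methyl (Z)-3-[2-bromo-3,5-bis(triisopropylsilyloxy)phenoxy]-2-methoxy-3-[4-(3-methylbut-2-enyloxy)phenyl]prop-2-enoate | COC(=O)/C(OC)=C(\c1ccc(OCC=C(C)C)cc1)Oc1cc(O[Si](C(C)C)(C(C)C)C(C)C)cc(O[Si](C(C)C)(C(C)C)C(C)C)c1Br
F5 | step 3 | methyl (E)-2-methoxy-3-[4-(3-methylbut-2-enyloxy)phenyl]-3-(trifluoromethylsulfonyloxy)prop-2-enoate | COC(=O)/C(OC)=C(/c1ccc(OCC=C(C)C)cc1)OS(=O)(=O)C(F)(F)F
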